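If you want to know what stands in these flasks, write first the balance of the partner charged in the smaller amount.

| flask | solid substrate | reagent | free catalyst | second catalyst | remark | time |
|---|---|---|---|---|---|---|
| Saturday's | 0.25 M | 0.45 M | 4 mM | 2.2 mM | run made earlier |  |
| Wednesday's | 0.50 M | 0.30 M | 4 mM | 2.2 mM | run made earlier |  |
| dawn | 0.25 M | 0.300 M | 4.0 mM | 2.2 mM |  | 8.0 d |
| noon | 0.25 M | 0.300 M | 6.0 mM | 2.2 mM |  | 8.0 d |
| dusk | 0.25 M | 0.300 M | 10 mM | 2.2 mM |  | 8.0 d |
| winter | 0.25 M | 0.300 M | 15 mM | 2.2 mM |  | 8.0 d |
| autumn | 0.25 M | 0.300 M | 20 mM | 2.2 mM |  | 8.0 d |

- Saturday's (time / d: intermediate / %, product / %): 0.250: 0.2, 0.2; 0.833: 1.1, 1.2; 1.25: 2.1, 2.5; 2.08: 2.0, 8.2; 3.00: 2.2, 15.7; 4.00: 2.8, 23.1; 5.00: 2.5, 31.7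
- Wednesday's (time / d: intermediate / %, product / %): 0.250: 0, 0.1; 0.833: 0.3, 0.4; 1.25: 1.2, 0.7; 2.08: 1.6, 4.3; 3.00: 2.0, 7.4; 4.00: 2.2, 11.0; 5.00: 2.2, 15.3

(scatter of a reading: 0.5 percentage points)

- solid, in amounts per volume of the solution: solid substrate
- the earlier runs were read with a standard deviation of 0.5 percentage points
- at the start none of the solid substrate is in solution
- "hardly changes" means that all values lie within two and a half points (for a concentration: within two and a half percent of the largest)
- no earlier run changes the charge of free catalyst; that part of a forecast is a guess

* amount of intermediate at the end, in percent of the solid substrate charged for dawn, noon, dusk, winter, autumn, in this order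
* how that number moves from the first to the last of them (rises, then falls / rises all the way / falls, then rises / hardly changes / falls all the way)

Add intermediate and product at the last reading of Saturday's run, 5.00 d: they come to 85.5 mM. Do the same for Wednesday's run at 5.00 d: they come to 87.5 mM, although that run holds twice the solid substrate. So read the two as equal within their scatter, but know that neither run varies the free catalyst.

Now take one reagent per product; this is an assumption, and the earlier runs give no reading of the reagent. In the asked flasks the solid substrate, at 0.25 M, is charged in a smaller amount than the reagent, at 0.300 M, so treat it as the limiting reagent. Once it has become product in full, 0.0500 M of reagent remains, which is 16.7% of the reagent's charge. Call this share the reagent floor. Reagent above the floor, scaled by the ratio of the charges, then counts what is not yet product. But it doesn't say in which form that material stands.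

The forecast gives 5.5%, 11%, 4.7%, 2.5% and 1.8%, with the shape "rises, then falls", and it argues at the slow end that “the intermediate builds as reagent falls”.

The flasks give 6.36%, 9.49%, 11.6%, 9.14% and 7.29%; the shape is "rises, then falls", turning at 8.7 mM of free catalyst.

    starting material + free catalyst → free catalyst + intermediate (k = 0.0690 M⁻¹ min⁻¹)
    reagent + second catalyst + intermediate → second catalyst + product (k = 2.40 M⁻² min⁻¹)
    solid substrate ⇌ starting material, rate k3*(cs3 - [starting material]) while solid is left; crystals form when [starting material] > cs3 (solubility = 0.0910 M, k = 4.10 × 10⁻⁴ min⁻¹)

Compare two times in dawn: the intermediate's half-life on its way to product, 0.35 d at 3.31 d, is shorter than the run's 8.0 d, and at that moment intermediate is made 1.07 times as fast as it is used up, each step taken net. Then count the reagent above the floor at 8.00 d: in dawn it stands for 45.9% of the solid substrate charged, and in autumn for 7.43%, of which intermediate is 7.29%.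

The data were generated by integration with constants of no real substance; scatter was added.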